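**Retrosynthetic overview**
1. Target 35 ⇐ TES ether 34 ⇐ C30 ester 32 ⇐ C25 polyenal 26 + C5 phosphonate 30 (HWE, then DIBAL-H/MnO2); 30 ⇐ chloroacetaldehyde 27 + ylide 28 (Wittig, then Arbuzov).
2. 26 ⇐ C20 aldehyde 21 + potassium dienolate of tiglic aldehyde (intermolecular vinylogous aldol condensation that forms the central C15=C15′ bond).
3. 21 ⇐ furanoid C15 enal 16 + C5 phosphonate 17 (HWE, then DIBAL-H/MnO2).
4. Dihydrofuran of 16 ⇐ α-hydroxyallene 12 (Au-catalysed 5-endo cyclisation, axis → C8) ⇐ syn alkynyl epoxide 11 (anti-SN2′ hydride) ⇐ dienyne 10 (OH-directed epoxidation) ⇐ enol triflate 6 + enyne 8 (Sonogashira); C3 comes from asymmetric transfer hydrogenation of ketoisophorone.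
5. Ring order: the cyclohexane is bought, then the oxirane (step 8), then the dihydrofuran (step 10).

Assumption: carotenoid numbering (C1–C8′) is used in the explanations; the target is (3R,5R,8R), i.e. 3-OH cis to the ring oxygen and the polyene chain at C8 trans to the C5 methyl.
General: from step 9 on, work under argon in dim light, chromatograph on Et3N-deactivated silica and avoid acid (C8 is an acid-labile doubly allylic ether centre).

Step 1
Reactants: 1 2,6,6-trimethylcyclohex-2-ene-1,4-dione (ketoisophorone)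
Product: 2 (4R)-4-hydroxy-2,6,6-trimethylcyclohex-2-en-1-one
Conditions: RuCl[(R,R)-TsDPEN](p-cymene) (0.5 mol%), i-PrOH, rt
Reagents that add atoms: none
Why: Noyori asymmetric transfer hydrogenation reduces only the less hindered C4 ketone, and the (R,R)-catalyst (alkenyl side as the π-substituent, by analogy with aryl ketones) sets the carbinol as R, which becomes C3 of the target.

Step 2
Reactants: 2 (4R)-4-hydroxy-2,6,6-trimethylcyclohex-2-en-1-one
Product: 3 (4S)-4-hydroxy-2,2,6-trimethylcyclohexan-1-one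
Conditions: H2 (5 bar), Raney Ni, MeOH, rt
Reagents that add atoms: none
Why: Heterogeneous hydrogenation of the enone C=C leaves the hindered ketone and the carbinol untouched (R→S is only a CIP change); the new C6 centre forms as a mixture and is erased in step 4.

Step 3
Reactants: 3 (4S)-4-hydroxy-2,2,6-trimethylcyclohexan-1-one
Product: 4 (4S)-2,2,6-trimethyl-4-(triethylsilyloxy)cyclohexan-1-one
Conditions: TESCl, imidazole, DMAP (cat.), CH2Cl2, 0 °C → rt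
Reagents that add atoms: chlorotriethylsilane CC[Si](Cl)(CC)CC
Why: Standard silylation masks the hydroxyl for the enolisation in step 4 and can later be removed without touching a TBDPS ether.

Step 4
Reactants: 4 (4S)-2,2,6-trimethyl-4-(triethylsilyloxy)cyclohexan-1-one
Product: 6 (4S)-2,6,6-trimethyl-4-(triethylsilyloxy)cyclohex-1-en-1-yl trifluoromethanesulfonate, via lithium enolate 5 (not isolated)
Conditions: LDA, THF, −78 → 0 °C; PhNTf2, 0 °C → rt
Reagents that add atoms: N-phenylbis(trifluoromethanesulfonimide) O=S(=O)(N(c1ccccc1)S(=O)(=O)C(F)(F)F)C(F)(F)F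
Why: The ketone can enolise only towards the methyl-bearing carbon, so O-triflation of the enolate gives a single tetrasubstituted enol triflate (C5=C6).

Step 5
Reactants: 7 (2E)-3-methylpent-2-en-4-yn-1-ol
Product: 8 tert-butyl{[(2E)-3-methylpent-2-en-4-yn-1-yl]oxy}diphenylsilane
Conditions: TBDPSCl, imidazole, DMF, rt
Reagents that add atoms: tert-butyl(chloro)diphenylsilane CC(C)(C)[Si](Cl)(c1ccccc1)c1ccccc1
Why: Silylation of the primary allylic alcohol removes the only other hydroxyl that could direct the epoxidation in step 8, and the TBDPS ether survives steps 6–10.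

Step 6
Reactants: 6 (4S)-2,6,6-trimethyl-4-(triethylsilyloxy)cyclohex-1-en-1-yl trifluoromethanesulfonate + 8 tert-butyl{[(2E)-3-methylpent-2-en-4-yn-1-yl]oxy}diphenylsilane
Product: 9 tert-butyl({(2E)-3-methyl-5-[(4S)-2,6,6-trimethyl-4-(triethylsilyloxy)cyclohex-1-en-1-yl]pent-2-en-4-yn-1-yl}oxy)diphenylsilane
Conditions: Pd(PPh3)4 (5 mol%), CuI (10 mol%), Et3N, DMF, 50 °C
Reagents that add atoms: none
Why: Sonogashira coupling of the enol triflate with the terminal alkyne forms C6–C7 and carries the bought (E)-C9=C10 geometry into the dienyne.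

Step 7
Reactants: 9 tert-butyl({(2E)-3-methyl-5-[(4S)-2,6,6-trimethyl-4-(triethylsilyloxy)cyclohex-1-en-1-yl]pent-2-en-4-yn-1-yl}oxy)diphenylsilane
Product: 10 (1S)-4-[(3E)-5-{[tert-butyl(diphenyl)silyl]oxy}-3-methylpent-3-en-1-yn-1-yl]-3,5,5-trimethylcyclohex-3-en-1-ol
Conditions: PPTS (0.1 eq), MeOH/CH2Cl2, 0 °C → rt
Reagents that add atoms: none
Why: Mild acid methanolysis removes the secondary TES ether far faster than the primary TBDPS ether, freeing the C3 hydroxyl as the directing group.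

Step 8
Reactants: 10 (1S)-4-[(3E)-5-{[tert-butyl(diphenyl)silyl]oxy}-3-methylpent-3-en-1-yn-1-yl]-3,5,5-trimethylcyclohex-3-en-1-ol
Product: 11 (1R,3R,6R)-6-[(3E)-5-{[tert-butyl(diphenyl)silyl]oxy}-3-methylpent-3-en-1-yn-1-yl]-1,5,5-trimethyl-7-oxabicyclo[4.1.0]heptan-3-ol
Conditions: VO(acac)2 (5 mol%), t-BuOOH (1.5 eq, decane), toluene, 0 °C → rt
Reagents that add atoms: tert-butyl hydroperoxide CC(C)(C)OO
Why: Vanadium-catalysed hydroxyl-directed epoxidation delivers oxygen to the C5=C6 face syn to the homoallylic C3–OH (sets C5 and C6, epoxide cis to OH), while the undirected C9=C10 bond is untouched.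

Step 9
Reactants: 11 (1R,3R,6R)-6-[(3E)-5-{[tert-butyl(diphenyl)silyl]oxy}-3-methylpent-3-en-1-yn-1-yl]-1,5,5-trimethyl-7-oxabicyclo[4.1.0]heptan-3-ol
Product: 12 (1R,3R)-4-[(3E)-5-{[tert-butyl(diphenyl)silyl]oxy}-3-methylpenta-1,3-dien-1-ylidene]-3,5,5-trimethylcyclohexane-1,3-diol (allene axis S)
Conditions: IPrCuCl (5 mol%), NaOt-Bu (5 mol%), PMHS (3 eq Si–H), toluene, 0 °C → rt; K2CO3, MeOH work-up
Reagents that add atoms: none
Why: Copper hydride SN2′ reduction of the propargylic oxirane is expected to go anti, as organocopper SN2′ reactions do, putting H on C8 opposite the breaking C6–O bond and so giving the (S) allene axis with C5–OH retained; DIBAL-H is not used because its oxygen-directed hydride delivery leads to the opposite, natural (6R)-type axis from such epoxides.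

Step 10
Reactants: 12 (1R,3R)-4-[(3E)-5-{[tert-butyl(diphenyl)silyl]oxy}-3-methylpenta-1,3-dien-1-ylidene]-3,5,5-trimethylcyclohexane-1,3-diol (allene axis S)
Product: 13 (2R,6R,7aR)-2-[(2E)-4-{[tert-butyl(diphenyl)silyl]oxy}but-2-en-2-yl]-4,4,7a-trimethyl-2,4,5,6,7,7a-hexahydro-1-benzofuran-6-ol
Conditions: AuCl3 (2 mol%), THF, rt
Reagents that add atoms: none
Why: Gold-catalysed 5-endo cycloisomerisation of the α-hydroxyallene adds the C5 oxygen to C8 in the plane of the C6 substituents, so axis-to-centre chirality transfer sets C8 as R (chain trans to the C5 methyl) and leaves the C6=C7 bond.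

Step 11
Reactants: 13 (2R,6R,7aR)-2-[(2E)-4-{[tert-butyl(diphenyl)silyl]oxy}but-2-en-2-yl]-4,4,7a-trimethyl-2,4,5,6,7,7a-hexahydro-1-benzofuran-6-ol
Product: 14 (2R,6R,7aR)-2-[(2E)-4-hydroxybut-2-en-2-yl]-4,4,7a-trimethyl-2,4,5,6,7,7a-hexahydro-1-benzofuran-6-ol
Conditions: TBAF, THF, 0 °C → rt
Reagents that add atoms: none
Why: Fluoride desilylation is non-acidic, so the C8 ether centre is not put at risk.

Step 12
Reactants: 14 (2R,6R,7aR)-2-[(2E)-4-hydroxybut-2-en-2-yl]-4,4,7a-trimethyl-2,4,5,6,7,7a-hexahydro-1-benzofuran-6-ol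
Product: 15 (2E)-3-[(2R,6R,7aR)-6-hydroxy-4,4,7a-trimethyl-2,4,5,6,7,7a-hexahydro-1-benzofuran-2-yl]but-2-enal
Conditions: MnO2 (15 eq), CH2Cl2, rt
Reagents that add atoms: none
Why: Activated MnO2 oxidises only the primary allylic alcohol, leaving the saturated secondary C3–OH untouched.

Step 13
Reactants: 15 (2E)-3-[(2R,6R,7aR)-6-hydroxy-4,4,7a-trimethyl-2,4,5,6,7,7a-hexahydro-1-benzofuran-2-yl]but-2-enal
Product: 16 (2E)-3-[(2R,6R,7aR)-4,4,7a-trimethyl-6-(triethylsilyloxy)-2,4,5,6,7,7a-hexahydro-1-benzofuran-2-yl]but-2-enal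
Conditions: TESCl, imidazole, CH2Cl2, 0 °C
Reagents that add atoms: chlorotriethylsilane CC[Si](Cl)(CC)CC
Why: Silylation keeps the hydroxyl from quenching the carbanions and the dienolate of steps 14, 18 and 21.

Step 14
Reactants: 16 (2E)-3-[(2R,6R,7aR)-4,4,7a-trimethyl-6-(triethylsilyloxy)-2,4,5,6,7,7a-hexahydro-1-benzofuran-2-yl]but-2-enal + 17 ethyl (2E)-4-(diethoxyphosphoryl)-3-methylbut-2-enoate
Product: 19 ethyl (2E,4E,6E)-3-methyl-7-[(2R,6R,7aR)-4,4,7a-trimethyl-6-(triethylsilyloxy)-2,4,5,6,7,7a-hexahydro-1-benzofuran-2-yl]octa-2,4,6-trienoate, via lithiated phosphonate 18 (not isolated)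
Conditions: LiHMDS, THF/DMPU, −78 °C; then 16, −78 → 0 °C
Reagents that add atoms: none
Why: Horner–Wadsworth–Emmons olefination with the preformed anion at low temperature forms C11=C12 as E without enolising towards C8; about 10% of the 13Z isomer is expected and is removed by chromatography.

Step 15
Reactants: 19 ethyl (2E,4E,6E)-3-methyl-7-[(2R,6R,7aR)-4,4,7a-trimethyl-6-(triethylsilyloxy)-2,4,5,6,7,7a-hexahydro-1-benzofuran-2-yl]octa-2,4,6-trienoate
Product: 20 (2E,4E,6E)-3-methyl-7-[(2R,6R,7aR)-4,4,7a-trimethyl-6-(triethylsilyloxy)-2,4,5,6,7,7a-hexahydro-1-benzofuran-2-yl]octa-2,4,6-trien-1-ol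
Conditions: DIBAL-H (2.5 eq), CH2Cl2, −78 °C; Rochelle salt work-up
Reagents that add atoms: none
Why: DIBAL-H reduces the conjugated ester 1,2 to the allylic alcohol and touches neither the alkenes nor the silyl ether.

Step 16
Reactants: 20 (2E,4E,6E)-3-methyl-7-[(2R,6R,7aR)-4,4,7a-trimethyl-6-(triethylsilyloxy)-2,4,5,6,7,7a-hexahydro-1-benzofuran-2-yl]octa-2,4,6-trien-1-ol
Product: 21 (2E,4E,6E)-3-methyl-7-[(2R,6R,7aR)-4,4,7a-trimethyl-6-(triethylsilyloxy)-2,4,5,6,7,7a-hexahydro-1-benzofuran-2-yl]octa-2,4,6-trienal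
Conditions: MnO2 (15 eq), CH2Cl2, rt
Reagents that add atoms: none
Why: MnO2 oxidation of the polyenyl alcohol gives the C20 aldehyde under neutral conditions, as in retinol → retinal.

Step 17
Reactants: 22 (2E)-2-methylbut-2-enal (tiglic aldehyde)
Product: 23 trimethyl[(2-methylbuta-1,3-dien-1-yl)oxy]silane
Conditions: TMSOTf, Et3N, Et2O, 0 °C
Reagents that add atoms: trimethylsilyl trifluoromethanesulfonate C[Si](C)(C)OS(=O)(=O)C(F)(F)F
Why: O-silylation with γ-deprotonation gives the silyl dienol ether, a storable precursor of the C5 dienolate.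

Step 18
Reactants: 21 (2E,4E,6E)-3-methyl-7-[(2R,6R,7aR)-4,4,7a-trimethyl-6-(triethylsilyloxy)-2,4,5,6,7,7a-hexahydro-1-benzofuran-2-yl]octa-2,4,6-trienal + 23 trimethyl[(2-methylbuta-1,3-dien-1-yl)oxy]silane
Product: 26 (2E,4E,6E,8E,10E)-2,7-dimethyl-11-[(2R,6R,7aR)-4,4,7a-trimethyl-6-(triethylsilyloxy)-2,4,5,6,7,7a-hexahydro-1-benzofuran-2-yl]dodeca-2,4,6,8,10-pentaenal, via potassium dienolate 24 (not isolated), via potassium aldolate 25 (not isolated)
Conditions: 23 (1.1 eq), t-BuOK (1.1 eq), THF, −40 °C; then 21, −78 → 0 °C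
Reagents that add atoms: none
Why: Vinylogous aldol condensation, in which the potassium dienolate adds 1,2 through its γ-carbon to the retinal-type aldehyde and the aldolate loses KOH by E1cB, forms the central C15=C15′ bond and the α-methyl enal, both as the thermodynamic E isomers.

Step 19
Reactants: 27 chloroacetaldehyde + 28 ethyl 2-(triphenyl-λ5-phosphanylidene)propanoate
Product: 29 ethyl (2E)-4-chloro-2-methylbut-2-enoate
Conditions: 27 (50 wt% in water, 1.3 eq), CH2Cl2, 0 °C → rt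
Reagents that add atoms: none
Why: Wittig olefination with the stabilised α-methyl ylide gives the (E)-trisubstituted enoate with the chlorine placed unambiguously at C4, which fixes the later C9′=C10′ geometry.

Step 20
Reactants: 29 ethyl (2E)-4-chloro-2-methylbut-2-enoate
Product: 30 ethyl (2E)-4-(diethoxyphosphoryl)-2-methylbut-2-enoate
Conditions: P(OEt)3 (1.3 eq), NaI (10 mol%), neat, 130 °C, EtCl distilled off
Reagents that add atoms: triethyl phosphite CCOP(OCC)OCC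
Why: The iodide-catalysed Michaelis–Arbuzov reaction of the allylic chloride gives the allylic phosphonate and leaves the (E)-enoate unchanged.

Step 21
Reactants: 26 (2E,4E,6E,8E,10E)-2,7-dimethyl-11-[(2R,6R,7aR)-4,4,7a-trimethyl-6-(triethylsilyloxy)-2,4,5,6,7,7a-hexahydro-1-benzofuran-2-yl]dodeca-2,4,6,8,10-pentaenal + 30 ethyl (2E)-4-(diethoxyphosphoryl)-2-methylbut-2-enoate
Product: 32 ethyl (2E,4E,6E,8E,10E,12E,14E)-2,6,11-trimethyl-15-[(2R,6R,7aR)-4,4,7a-trimethyl-6-(triethylsilyloxy)-2,4,5,6,7,7a-hexahydro-1-benzofuran-2-yl]hexadeca-2,4,6,8,10,12,14-heptaenoate, via lithiated phosphonate 31 (not isolated)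
Conditions: LiHMDS, THF/DMPU, −78 °C; then 26, −78 → 0 °C
Reagents that add atoms: none
Why: Horner–Wadsworth–Emmons olefination of the α-methyl enal with the preformed vinylogous phosphonate anion forms C11′=C12′ as E and brings in the (E)-2-methyl enoate terminus; minor Z isomers are removed by chromatography.

Step 22
Reactants: 32 ethyl (2E,4E,6E,8E,10E,12E,14E)-2,6,11-trimethyl-15-[(2R,6R,7aR)-4,4,7a-trimethyl-6-(triethylsilyloxy)-2,4,5,6,7,7a-hexahydro-1-benzofuran-2-yl]hexadeca-2,4,6,8,10,12,14-heptaenoate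
Product: 33 (2E,4E,6E,8E,10E,12E,14E)-2,6,11-trimethyl-15-[(2R,6R,7aR)-4,4,7a-trimethyl-6-(triethylsilyloxy)-2,4,5,6,7,7a-hexahydro-1-benzofuran-2-yl]hexadeca-2,4,6,8,10,12,14-heptaen-1-ol
Conditions: DIBAL-H (2.5 eq), CH2Cl2, −78 °C; Rochelle salt work-up
Reagents that add atoms: none
Why: DIBAL-H reduces the polyenoate 1,2 to the allylic alcohol without touching the polyene, the cyclic ether or the silyl ether.

Step 23
Reactants: 33 (2E,4E,6E,8E,10E,12E,14E)-2,6,11-trimethyl-15-[(2R,6R,7aR)-4,4,7a-trimethyl-6-(triethylsilyloxy)-2,4,5,6,7,7a-hexahydro-1-benzofuran-2-yl]hexadeca-2,4,6,8,10,12,14-heptaen-1-ol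
Product: 34 (2E,4E,6E,8E,10E,12E,14E)-2,6,11-trimethyl-15-[(2R,6R,7aR)-4,4,7a-trimethyl-6-(triethylsilyloxy)-2,4,5,6,7,7a-hexahydro-1-benzofuran-2-yl]hexadeca-2,4,6,8,10,12,14-heptaenal
Conditions: MnO2 (15 eq), CH2Cl2, rt
Reagents that add atoms: none
Why: MnO2 oxidises the polyenyl allylic alcohol to the C30 aldehyde under neutral conditions that spare C8.

Step 24
Reactants: 34 (2E,4E,6E,8E,10E,12E,14E)-2,6,11-trimethyl-15-[(2R,6R,7aR)-4,4,7a-trimethyl-6-(triethylsilyloxy)-2,4,5,6,7,7a-hexahydro-1-benzofuran-2-yl]hexadeca-2,4,6,8,10,12,14-heptaenal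
Product: 35 (2E,4E,6E,8E,10E,12E,14E)-15-[(2R,6R,7aR)-6-hydroxy-4,4,7a-trimethyl-2,4,5,6,7,7a-hexahydro-1-benzofuran-2-yl]-2,6,11-trimethylhexadeca-2,4,6,8,10,12,14-heptaenal
Conditions: TBAF, AcOH (1:1), THF, 0 °C → rt
Reagents that add atoms: none
Why: Buffered fluoride removes the TES ether without acid (C8) or strong base (polyenal), giving the (3R,5R,8R) target.

**Compound list**
1 | 2,6,6-trimethylcyclohex-2-ene-1,4-dione (ketoisophorone) | CC1=CC(=O)CC(C)(C)C1=O | starting material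
2 | (4R)-4-hydroxy-2,6,6-trimethylcyclohex-2-en-1-one | O=C1C(C)(C)C[C@@H](O)C=C1C | intermediate
3 | (4S)-4-hydroxy-2,2,6-trimethylcyclohexan-1-one (both C6 epimers) | O=C1C(C)(C)C[C@@H](O)CC1C | intermediate
4 | (4S)-2,2,6-trimethyl-4-(triethylsilyloxy)cyclohexan-1-one (both C6 epimers) | O=C1C(C)(C)C[C@@H](O[Si](CC)(CC)CC)CC1C | intermediate
5 | lithium (4S)-2,6,6-trimethyl-4-(triethylsilyloxy)cyclohex-1-en-1-olate (not isolated) | CC1(C)C[C@@H](O[Si](CC)(CC)CC)CC(C)=C1[O-].[Li+] | intermediate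
6 | (4S)-2,6,6-trimethyl-4-(triethylsilyloxy)cyclohex-1-en-1-yl trifluoromethanesulfonate | CC1(C)C[C@@H](O[Si](CC)(CC)CC)CC(C)=C1OS(=O)(=O)C(F)(F)F | intermediate
7 | (2E)-3-methylpent-2-en-4-yn-1-ol | C#C/C(C)=C/CO | starting material
8 | tert-butyl{[(2E)-3-methylpent-2-en-4-yn-1-yl]oxy}diphenylsilane | C#C/C(C)=C/CO[Si](c1ccccc1)(c1ccccc1)C(C)(C)C | intermediate
9 | tert-butyl({(2E)-3-methyl-5-[(4S)-2,6,6-trimethyl-4-(triethylsilyloxy)cyclohex-1-en-1-yl]pent-2-en-4-yn-1-yl}oxy)diphenylsilane | CC1(C)C[C@@H](O[Si](CC)(CC)CC)CC(C)=C1C#C/C(C)=C/CO[Si](c1ccccc1)(c1ccccc1)C(C)(C)C | intermediate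
10 | (1S)-4-[(3E)-5-{[tert-butyl(diphenyl)silyl]oxy}-3-methylpent-3-en-1-yn-1-yl]-3,5,5-trimethylcyclohex-3-en-1-ol | CC1(C)C[C@@H](O)CC(C)=C1C#C/C(C)=C/CO[Si](c1ccccc1)(c1ccccc1)C(C)(C)C | intermediate
11 | (1R,3R,6R)-6-[(3E)-5-{[tert-butyl(diphenyl)silyl]oxy}-3-methylpent-3-en-1-yn-1-yl]-1,5,5-trimethyl-7-oxabicyclo[4.1.0]heptan-3-ol (epoxide cis to OH) | CC1(C)C[C@@H](O)C[C@@]2(C)O[C@@]12C#C/C(C)=C/CO[Si](c1ccccc1)(c1ccccc1)C(C)(C)C | intermediate
12 | (1R,3R)-4-[(3E)-5-{[tert-butyl(diphenyl)silyl]oxy}-3-methylpenta-1,3-dien-1-ylidene]-3,5,5-trimethylcyclohexane-1,3-diol, allene axis S (H-8 anti to the former C6–O bond) | CC1(C)C[C@@H](O)C[C@@](C)(O)C1=[C@@]=C([H])/C(C)=C/CO[Si](c1ccccc1)(c1ccccc1)C(C)(C)C | intermediate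
13 | (2R,6R,7aR)-2-[(2E)-4-{[tert-butyl(diphenyl)silyl]oxy}but-2-en-2-yl]-4,4,7a-trimethyl-2,4,5,6,7,7a-hexahydro-1-benzofuran-6-ol | CC(C)(C)[Si](c1ccccc1)(c1ccccc1)OC/C=C(\C)[C@H]1C=C2C(C)(C)C[C@@H](O)C[C@@]2(C)O1 | intermediate
14 | (2R,6R,7aR)-2-[(2E)-4-hydroxybut-2-en-2-yl]-4,4,7a-trimethyl-2,4,5,6,7,7a-hexahydro-1-benzofuran-6-ol | OC/C=C(\C)[C@H]1C=C2C(C)(C)C[C@@H](O)C[C@@]2(C)O1 | intermediate
15 | (2E)-3-[(2R,6R,7aR)-6-hydroxy-4,4,7a-trimethyl-2,4,5,6,7,7a-hexahydro-1-benzofuran-2-yl]but-2-enal | O=C/C=C(\C)[C@H]1C=C2C(C)(C)C[C@@H](O)C[C@@]2(C)O1 | intermediate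
16 | (2E)-3-[(2R,6R,7aR)-4,4,7a-trimethyl-6-(triethylsilyloxy)-2,4,5,6,7,7a-hexahydro-1-benzofuran-2-yl]but-2-enal | O=C/C=C(\C)[C@H]1C=C2C(C)(C)C[C@@H](O[Si](CC)(CC)CC)C[C@@]2(C)O1 | intermediate
17 | ethyl (2E)-4-(diethoxyphosphoryl)-3-methylbut-2-enoate (triethyl 3-methyl-4-phosphonocrotonate) | CCOC(=O)/C=C(\C)CP(=O)(OCC)OCC | starting material
18 | lithium salt of the C4 carbanion of 17 (not isolated) | [Li+].CCOC(=O)C=C(C)[CH-]P(=O)(OCC)OCC | intermediate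
19 | ethyl (2E,4E,6E)-3-methyl-7-[(2R,6R,7aR)-4,4,7a-trimethyl-6-(triethylsilyloxy)-2,4,5,6,7,7a-hexahydro-1-benzofuran-2-yl]octa-2,4,6-trienoate | CCOC(=O)/C=C(C)/C=C/C=C(\C)[C@H]1C=C2C(C)(C)C[C@@H](O[Si](CC)(CC)CC)C[C@@]2(C)O1 | intermediate
20 | (2E,4E,6E)-3-methyl-7-[(2R,6R,7aR)-4,4,7a-trimethyl-6-(triethylsilyloxy)-2,4,5,6,7,7a-hexahydro-1-benzofuran-2-yl]octa-2,4,6-trien-1-ol | OC/C=C(C)/C=C/C=C(\C)[C@H]1C=C2C(C)(C)C[C@@H](O[Si](CC)(CC)CC)C[C@@]2(C)O1 | intermediate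
21 | (2E,4E,6E)-3-methyl-7-[(2R,6R,7aR)-4,4,7a-trimethyl-6-(triethylsilyloxy)-2,4,5,6,7,7a-hexahydro-1-benzofuran-2-yl]octa-2,4,6-trienal | O=C/C=C(C)/C=C/C=C(\C)[C@H]1C=C2C(C)(C)C[C@@H](O[Si](CC)(CC)CC)C[C@@]2(C)O1 | intermediate
22 | (2E)-2-methylbut-2-enal (tiglic aldehyde) | C/C=C(\C)C=O | starting material
23 | trimethyl[(2-methylbuta-1,3-dien-1-yl)oxy]silane (E/Z mixture) | C=CC(C)=CO[Si](C)(C)C | intermediate
24 | potassium 2-methylbuta-1,3-dien-1-olate (not isolated) | [K+].[O-]C=C(C)C=C | intermediate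
25 | potassium alkoxide of (2E,6E,8E,10E)-5-hydroxy-2,7-dimethyl-11-[(2R,6R,7aR)-4,4,7a-trimethyl-6-(triethylsilyloxy)-2,4,5,6,7,7a-hexahydro-1-benzofuran-2-yl]dodeca-2,6,8,10-tetraenal (carbinol centre unassigned; not isolated) | [K+].O=C/C(C)=C/CC([O-])/C=C(C)/C=C/C=C(\C)[C@H]1C=C2C(C)(C)C[C@@H](O[Si](CC)(CC)CC)C[C@@]2(C)O1 | intermediate
26 | (2E,4E,6E,8E,10E)-2,7-dimethyl-11-[(2R,6R,7aR)-4,4,7a-trimethyl-6-(triethylsilyloxy)-2,4,5,6,7,7a-hexahydro-1-benzofuran-2-yl]dodeca-2,4,6,8,10-pentaenal | O=C/C(C)=C/C=C/C=C(C)/C=C/C=C(\C)[C@H]1C=C2C(C)(C)C[C@@H](O[Si](CC)(CC)CC)C[C@@]2(C)O1 | intermediate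
27 | chloroacetaldehyde (used as the 50 wt% aqueous solution) | ClCC=O | starting material
28 | ethyl 2-(triphenyl-λ5-phosphanylidene)propanoate | CCOC(=O)C(C)=P(c1ccccc1)(c1ccccc1)c1ccccc1 | starting material
29 | ethyl (2E)-4-chloro-2-methylbut-2-enoate | CCOC(=O)/C(C)=C/CCl | intermediate
30 | ethyl (2E)-4-(diethoxyphosphoryl)-2-methylbut-2-enoate | CCOC(=O)/C(C)=C/CP(=O)(OCC)OCC | intermediate
31 | lithium salt of the C4 carbanion of 30 (not isolated) | [Li+].CCOC(=O)C(C)=C[CH-]P(=O)(OCC)OCC | intermediate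
32 | ethyl (2E,4E,6E,8E,10E,12E,14E)-2,6,11-trimethyl-15-[(2R,6R,7aR)-4,4,7a-trimethyl-6-(triethylsilyloxy)-2,4,5,6,7,7a-hexahydro-1-benzofuran-2-yl]hexadeca-2,4,6,8,10,12,14-heptaenoate | CCOC(=O)/C(C)=C/C=C/C(C)=C/C=C/C=C(C)/C=C/C=C(\C)[C@H]1C=C2C(C)(C)C[C@@H](O[Si](CC)(CC)CC)C[C@@]2(C)O1 | intermediate
33 | (2E,4E,6E,8E,10E,12E,14E)-2,6,11-trimethyl-15-[(2R,6R,7aR)-4,4,7a-trimethyl-6-(triethylsilyloxy)-2,4,5,6,7,7a-hexahydro-1-benzofuran-2-yl]hexadeca-2,4,6,8,10,12,14-heptaen-1-ol | OC/C(C)=C/C=C/C(C)=C/C=C/C=C(C)/C=C/C=C(\C)[C@H]1C=C2C(C)(C)C[C@@H](O[Si](CC)(CC)CC)C[C@@]2(C)O1 | intermediate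
34 | (2E,4E,6E,8E,10E,12E,14E)-2,6,11-trimethyl-15-[(2R,6R,7aR)-4,4,7a-trimethyl-6-(triethylsilyloxy)-2,4,5,6,7,7a-hexahydro-1-benzofuran-2-yl]hexadeca-2,4,6,8,10,12,14-heptaenal | C\C(C=O)=C/C=C/C(C)=C/C=C/C=C(C)/C=C/C=C(\C)[C@H]1C=C2C(C)(C)C[C@@H](O[Si](CC)(CC)CC)C[C@@]2(C)O1 | intermediate
35 | (2E,4E,6E,8E,10E,12E,14E)-15-[(2R,6R,7aR)-6-hydroxy-4,4,7a-trimethyl-2,4,5,6,7,7a-hexahydro-1-benzofuran-2-yl]-2,6,11-trimethylhexadeca-2,4,6,8,10,12,14-heptaenal (CNP0118413.1) | C\C(C=O)=C/C=C/C(C)=C/C=C/C=C(C)/C=C/C=C(\C)[C@H]1C=C2C(C)(C)C[C@@H](O)C[C@@]2(C)O1 | target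

**Totals**
Total steps: 24. Longest linear sequence: 20 (steps 1–4, 6–16, 18, 21–24; steps 5, 17, 19 and 20 make the side fragments).

**Steps most likely to fail and fallbacks**

Step 9 (copper hydride SN2′ reduction). The oxirane is fully substituted, and the anti:syn ratio decides C8. The fallback sets out from 6 and 8, avoids the allene and comes back at 13. Hydroboration of 8 (pinacolborane, 5 mol% Cp2Zr(H)Cl) gives the (1E,3E)-dienylboronate F1. Suzuki coupling of F1 with 6 (PdCl2(dppf), K3PO4, THF/H2O, 60 °C) gives the bis-silyl triene F2. PPTS/MeOH gives the triene alcohol F3, and VO(acac)2/t-BuOOH gives the syn-5,6-epoxide F4. A trace of acid (CSA, CH2Cl2, 0 °C) then triggers the classical epoxide → furanoid rearrangement, in which the C5 oxygen captures the allylic cation at C8. This gives 13 together with its C8 epimer F5 in roughly equal amounts; they are separated by chromatography, and F5 can be re-equilibrated with acid and recycled.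

Step 10 (gold cyclisation). The vinyl-substituted allene may lose axial integrity or react at the diene. The fallback sets out from 12 and comes back at 13. N-Iodosuccinimide (CH2Cl2, 0 °C) effects the same stereospecific 5-endo O–C8 closure by iodoetherification and gives the 3-iodo-2,5-dihydrofuran F6. Pd(PPh3)4/Bu3SnH (THF, rt) then removes the vinylic iodine to give 13.

Step 18 (vinylogous aldol condensation). The dangers are α- versus γ-attack of the dienolate, incomplete dehydration of the δ-hydroxy enal and over-homologation. The fallback sets out from 21 and comes back at 26 by olefination instead of aldol chemistry, using phosphonate 30 that the route makes in steps 19–20. HWE reaction of 21 with the lithium anion of 30 (LiHMDS, THF/DMPU, −78 → 0 °C) gives the C25 ethyl ester F7. DIBAL-H (CH2Cl2, −78 °C) gives the C25 allylic alcohol F8, and MnO2 (CH2Cl2, rt) gives 26.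

Further compounds
F1 | step 9 | tert-butyl{[(2E,4E)-3-methyl-5-(4,4,5,5-tetramethyl-1,3,2-dioxaborolan-2-yl)penta-2,4-dien-1-yl]oxy}diphenylsilane | CC1(C)OB(/C=C/C(C)=C/CO[Si](c2ccccc2)(c2ccccc2)C(C)(C)C)OC1(C)C
F2 | step 9 | tert-butyl({(2E,4E)-3-methyl-5-[(4S)-2,6,6-trimethyl-4-(triethylsilyloxy)cyclohex-1-en-1-yl]penta-2,4-dien-1-yl}oxy)diphenylsilane | CC1(C)C[C@@H](O[Si](CC)(CC)CC)CC(C)=C1/C=C/C(C)=C/CO[Si](c1ccccc1)(c1ccccc1)C(C)(C)C
F3 | step 9 | (1S)-4-[(1E,3E)-5-{[tert-butyl(diphenyl)silyl]oxy}-3-methylpenta-1,3-dien-1-yl]-3,5,5-trimethylcyclohex-3-en-1-ol | CC1(C)C[C@@H](O)CC(C)=C1/C=C/C(C)=C/CO[Si](c1ccccc1)(c1ccccc1)C(C)(C)C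
F4 | step 9 | (1R,3R,6S)-6-[(1E,3E)-5-{[tert-butyl(diphenyl)silyl]oxy}-3-methylpenta-1,3-dien-1-yl]-1,5,5-trimethyl-7-oxabicyclo[4.1.0]heptan-3-ol | CC1(C)C[C@@H](O)C[C@@]2(C)O[C@@]12/C=C/C(C)=C/CO[Si](c1ccccc1)(c1ccccc1)C(C)(C)C
F5 | step 9 | (2S,6R,7aR)-2-[(2E)-4-{[tert-butyl(diphenyl)silyl]oxy}but-2-en-2-yl]-4,4,7a-trimethyl-2,4,5,6,7,7a-hexahydro-1-benzofuran-6-ol | CC(C)(C)[Si](c1ccccc1)(c1ccccc1)OC/C=C(\C)[C@@H]1C=C2C(C)(C)C[C@@H](O)C[C@@]2(C)O1
F6 | step 10 | (2S,6R,7aR)-2-[(2E)-4-{[tert-butyl(diphenyl)silyl]oxy}but-2-en-2-yl]-3-iodo-4,4,7a-trimethyl-2,4,5,6,7,7a-hexahydro-1-benzofuran-6-ol (same spatial arrangement at C2 as 13) | CC(C)(C)[Si](c1ccccc1)(c1ccccc1)OC/C=C(\C)[C@H]1C(I)=C2C(C)(C)C[C@@H](O)C[C@@]2(C)O1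
F7 | step 18 | ethyl (2E,4E,6E,8E,10E)-2,7-dimethyl-11-[(2R,6R,7aR)-4,4,7a-trimethyl-6-(triethylsilyloxy)-2,4,5,6,7,7a-hexahydro-1-benzofuran-2-yl]dodeca-2,4,6,8,10-pentaenoate | CCOC(=O)/C(C)=C/C=C/C=C(C)/C=C/C=C(\C)[C@H]1C=C2C(C)(C)C[C@@H](O[Si](CC)(CC)CC)C[C@@]2(C)O1
F8 | step 18 | (2E,4E,6E,8E,10E)-2,7-dimethyl-11-[(2R,6R,7aR)-4,4,7a-trimethyl-6-(triethylsilyloxy)-2,4,5,6,7,7a-hexahydro-1-benzofuran-2-yl]dodeca-2,4,6,8,10-pentaen-1-ol | OC/C(C)=C/C=C/C=C(C)/C=C/C=C(\C)[C@H]1C=C2C(C)(C)C[C@@H](O[Si](CC)(CC)CC)C[C@@]2(C)O1
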